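Decide first what to ask of the earlier runs. I ask not for a rate constant of a scheme you cannot see, but for how high the curve of target is heading.

| flask | starting material | protic impurity | remark | time |
|---|---|---|---|---|
| elm | 0.40 M | 0.16 M | run made earlier |  |
| oak | 1.6 M | 0.16 M | run made earlier |  |
| delta | 0.80 M | 0.160 M |  | 5.0 min |
| zeta | 0.80 M | 0.160 M |  | 30 min |
| alpha | 0.80 M | 0.160 M |  | 12 min |

| elm: time / min | elm: target / % | oak: time / min | oak: target / % |
|---|---|---|---|
| 0.417 | 1 | 0.417 | 3 |
| 0.667 | 5 | 0.667 | 1 |
| 1.00 | 5 | 1.00 | 4 |
| 1.33 | 7 | 1.33 | 8 |
| 2.00 | 14 | 2.00 | 11 |
| 3.00 | 20 | 3.00 | 19 |
| 5.00 | 22 | 5.00 | 26 |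

(scatter of a reading: 1.5 percentage points)

- the analysis behind the earlier runs scatters by 1.5 percentage points, standard deviation

- which of the two there is more of at the end, delta (over-reaction product / target)
- which of the two there is more of at the end, zeta (over-reaction product / target)
- which of the two there is more of at the end, alpha (over-reaction product / target)
- target at the end, in percent of the starting material charged, delta
- target at the end, in percent of the starting material charged, zeta
- target at the end, in percent of the starting material charged, alpha

You may pool elm and oak, I think, although the oak charge is 4.00 times the elm charge. At 2.00 min elm reads higher, 14% against 11%, and at 5.00 min lower, 22% against 26%, so the gaps change sign and look like the scatter of 1.5 percentage points. The objection is the protic impurity, which is 40.0% of the charge in elm and 10.0% in oak. Yet the percentages do not visibly part, so I carry them to 0.80 M, where the impurity stands at the same 0.160 M.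

The pooled means are 4.50% at 1.00 min, 19.5% at 3.00 min and 24.0% at 5.00 min. Over these equal steps of 2.00 min the gains are 15 points and then 4.5 points, so each step keeps a factor 0.300 of the one before. If that factor holds, the remaining steps form a geometric series, and you get the ceiling, the level at which the rise of target ends, 25.9%.

Now the doubts. Elm by itself gives 22.3% and oak by itself 32.1%, so the ceiling is a wide band, and the pooled value is a reading inside it, with the scatter of the readings on it. Worse, a bending curve may also be target already being consumed, and the readings stop at 5.00 min, so they cannot say how long the height lasts. I therefore commit to this: delta near 24.0%, read directly, with target ahead; alpha near the ceiling, with target ahead; zeta lower, by an amount I cannot reckon, with over-reaction product ahead.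

The forecast, made from the same runs, gave 24% for delta, 20% for alpha and 6% for zeta, with over-reaction product ahead in alpha, reasoning that by then “the target is falling”.

The flask gives 25.4% in delta, 28.3% in alpha and 13.2% in zeta, and target leads in alpha over 21.1% of over-reaction product. The forward step from target to isomer of the product has a half-life of 1.3 min, shorter than delta's 5.0 min. Alpha stands 2.4 points above the ceiling, inside the band, and zeta at about half of it. If I draw one steady halving from the ceiling at 12 min down to the value of zeta at 30 min, a rough reckoning and not a constant of the flask, its half-life is about 18.4 min.

    starting material ⇌ intermediate A (K = 31.0, k = 0.920 /min)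
    starting material → intermediate B (k = 0.110 /min)
    intermediate A → target (k = 0.220 /min)
    intermediate B → intermediate C (k = 0.110 /min)
    intermediate B → intermediate D (k = 0.0570 /min)
    intermediate D → intermediate E (k = 0.0120 /min)
    intermediate A → intermediate B (k = 0.00930 /min)
    intermediate C ⇌ intermediate E (K = 25.0, k = 0.0720 /min)
    starting material + protic impurity → quenched substrate (k = 2.50 /M/min)
    target ⇌ isomer of the product (K = 0.530, k = 0.540 /min)
    target → over-reaction product (k = 0.0780 /min)

Take the alpha flask left until 20 min: the ceiling, halved every 18.4 min from 12 min on, gives 19.2%. The computed flask holds 21.1%.

The data come from a simulation on assumed constants; the scatter is artificial.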